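Which flask holds most complex with three exchanged at 3.0 min, and how far apart do they lie? The meeting had this before it.

| setting | south-east | east | north-east | spring | noon | dusk |
|---|---|---|---|---|---|---|
| starting complex | 10 mM | 10 mM | 10 mM | 10 mM | 10 mM | 10 mM (fed, over 80 s) |
| incoming ligand | 25 mM | 12 mM | 50 mM | 25.0 mM | 25.0 mM (fed, over 80 s) | 25.0 mM |
| remark | run made earlier | run made earlier | run made earlier | everything together at the start | all else is in the flask from the start; the feed brings no volume worth counting | all else is in the flask from the start; the feed brings no volume worth counting |
| time |  |  |  | 3.0 min | 3.0 min | 3.0 min |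

| run | time / min | complex with three exchanged / % | complex with one exchanged / % | starting complex / % |
|---|---|---|---|---|
| south-east | 0.167 | 0.1 | 11.5 | 89.0 |
| south-east | 0.500 | 1.5 | 21.9 | 70.7 |
| south-east | 0.833 | 5.5 | 26.4 | 57.2 |
| south-east | 1.33 | 13.0 | 28.4 | 44.3 |
| south-east | 2.00 | 23.4 | 26.7 | 32.3 |
| south-east | 2.50 | 29.7 | 25.2 | 27.2 |
| south-east | 3.00 | 35.6 | 23.3 | 23.4 |
| east | 0.333 | 0 | 9.7 | 89.4 |
| east | 0.667 | 0.9 | 15.0 | 80.6 |
| east | 1.00 | 0.5 | 20.9 | 73.9 |
| east | 1.33 | 2.9 | 21.9 | 67.2 |
| east | 1.50 | 3.0 | 22.6 | 63.5 |
| east | 2.00 | 5.9 | 24.2 | 57.7 |
| east | 2.50 | 7.5 | 24.8 | 52.2 |
| north-east | 0.200 | 0.9 | 19.0 | 74.8 |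
| north-east | 0.333 | 5.1 | 25.3 | 62.3 |
| north-east | 0.417 | 7.1 | 28.5 | 56.6 |
| north-east | 0.667 | 16.1 | 28.9 | 41.5 |
| north-east | 1.00 | 30.4 | 25.9 | 29.0 |
| north-east | 1.50 | 48.6 | 20.4 | 17.2 |
| north-east | 2.50 | 71.8 | 11.2 | 6.2 |

(each reading ± 0.5 percentage points)

- percentages count the starting complex that a species holds: one side product counts as two
- what may be going on: complex with one exchanged + incoming ligand -> leaving ligand + complex with two exchanged; starting complex + complex with one exchanged -> side product; starting complex + incoming ligand -> leaving ligand + complex with one exchanged; complex with two exchanged + incoming ligand -> leaving ligand + complex with three exchanged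

- the flask that comes out highest in amount of complex with three exchanged, in percent of the starting complex charged, or "all alike" when all lie within 1.5 percentage points (spring / noon / dusk / all alike)
- complex with three exchanged at the end, in percent of the starting complex charged, spring
- complex with three exchanged at the end, in percent of the starting complex charged, noon
- complex with three exchanged at the end, in percent of the starting complex charged, dusk

The chair noted that the south-east run has the charges of spring, so spring repeats it. One member argued that a steady feed over 80 s delivers its charge on average 0.667 min late. Both fed flasks should therefore run about that far behind spring. Another member wanted a measure free of the clock. She divided the rise of complex with three exchanged by the fall of starting complex between 2.00 min and 3.00 min in the south-east run, and read 1.37. She called this reading the exchange return, y: points of complex with three exchanged gained per point of starting complex lost. The clock does not enter this ratio, but the stage does: between 0.500 min and 0.833 min the same division reads 0.296, so y belongs to the stretch it was read on.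

The secretary reckoned on from this, apart from the forecast. At 2.33 min the south-east readings put starting complex near 28.9%. Taking y back from the last south-east reading then gives 28.1% for each fed flask. The forecast named spring, with 35.5% for spring, 27.5% for noon and 28.2% for dusk: “Both fed flasks lose time, so spring wins.” The secretary's figure does not part noon from dusk, but the forecast does. The meeting agreed to watch starting complex beside the product.

The flasks gave 35.5% for spring, 27.4% for noon and 28.1% for dusk. So spring came highest, 7.4 percentage points above dusk.

    complex with one exchanged + incoming ligand → leaving ligand + complex with two exchanged (k = 0.711 M⁻¹ s⁻¹)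
    starting complex + complex with one exchanged → side product (k = 0.195 M⁻¹ s⁻¹)
    starting complex + incoming ligand → leaving ligand + complex with one exchanged (k = 0.486 M⁻¹ s⁻¹)
    complex with two exchanged + incoming ligand → leaving ligand + complex with three exchanged (k = 1.62 M⁻¹ s⁻¹)

The neighbour is spring left until 5.0 min. Its starting complex stood at 14.2%, which is 8.8 points below spring at 3.00 min. Multiplying that fall by y and adding it to the 35.5% of spring gives 47.6%. The return was read between earlier times, so this carries it past its readings. The neighbour flask held 50.3% of complex with three exchanged at 5.00 min.

The runs are calculated with constants of no real substance; the scatter is artificial.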